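**Strategy.** Numbered as a cyclohepta[b]furan-2-one (O1, C2, C3, C3a, C4–C8, C8a; side chain C1'–C4'), the target is opened at C5–C6 after joining the C7 oxygen to C3a. The atoms C6=C7–O–C3a–C4=C5 then form an allyl vinyl ether held on a tetrahydrofuran ring (O, C7, C8, C8a, C3a), a D-arabinofuranose in disguise that is cut from diacetone D-mannose. One Claisen shift enlarges this ring to the cyclohept-4-enone, forms C5–C6, sets the C6 methyl centre and unveils the C7 ketone, while the trans C8/C8a oxygens are carried through untouched. The precursor is (Z)-2-ethylidene-5-vinyltetrahydrofuran 11 with O-benzyl at C8 and O-TBS at C8a.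

Key step: step 8

Remark: the locants of the target skeleton are used for all compounds, including the open-chain ones. Ethyl 1-propenyl ether is taken as the commercial E/Z mixture, so 15, 16, 17 and 22 are epimer mixtures at C3 (15 and 16 also at the acetal carbon); these converge in steps 12 and 15.

Step 1
Reactants: 1 2,3:5,6-di-O-isopropylidene-α-D-mannofuranose
Product: 2 1,2-dideoxy-3,4:6,7-di-O-isopropylidene-D-manno-hept-1-enitol (free 5-OH)
Conditions: Ph3PCH3Br, n-BuLi, THF, −20 °C → reflux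
Reagents that add atoms: methyltriphenylphosphonium bromide, C[P+](c1ccccc1)(c1ccccc1)c1ccccc1.[Br-]
Why: Wittig methylenation of the aldehyde form of the lactol; the ylide carbon becomes C5, mannose C1–C4 become C4, C3a, C8a and C8 with unchanged configuration, and the former ring oxygen is released as the C8 hydroxyl.

Step 2
Reactants: 2 1,2-dideoxy-3,4:6,7-di-O-isopropylidene-D-manno-hept-1-enitol
Product: 3 5-O-benzyl-1,2-dideoxy-3,4:6,7-di-O-isopropylidene-D-manno-hept-1-enitol
Conditions: NaH, BnBr, Bu4NI (cat.), DMF, 0 °C → rt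
Reagents that add atoms: benzyl bromide, BrCc1ccccc1
Why: Williamson ether synthesis on the only free hydroxyl places the long-lived benzyl group on the C8 oxygen.

Step 3
Reactants: 3 5-O-benzyl-1,2-dideoxy-3,4:6,7-di-O-isopropylidene-D-manno-hept-1-enitol
Product: 5 2-O-benzyl-5,6-dideoxy-3,4-O-isopropylidene-aldehydo-D-arabino-hex-5-enose, via 6,7-diol 4 (not isolated)
Conditions: H5IO6, EtOAc, rt
Reagents that add atoms: none
Why: Periodic acid hydrolyses the less hindered terminal acetonide and then cleaves the freed glycol (Malaprade cleavage) in one pot, which leaves the aldehyde carbon C7 next to C8 and touches no stereocentre.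

Step 4
Reactants: 5 2-O-benzyl-5,6-dideoxy-3,4-O-isopropylidene-aldehydo-D-arabino-hex-5-enose
Product: 6 3-O-benzyl-1,1-dibromo-1,2,6,7-tetradeoxy-4,5-O-isopropylidene-D-arabino-hepta-1,6-dienitol
Conditions: CBr4, PPh3, Zn, CH2Cl2, rt; then 5, 0 °C
Reagents that add atoms: carbon tetrabromide, BrC(Br)(Br)Br
Why: Corey–Fuchs dibromo-olefination (Wittig reaction of Ph3P=CBr2) runs without base, so the α-benzyloxy aldehyde should not epimerise at C8; the new carbon is C6.

Step 5
Reactants: 6 3-O-benzyl-1,1-dibromo-1,2,6,7-tetradeoxy-4,5-O-isopropylidene-D-arabino-hepta-1,6-dienitol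
Product: 8 (4R,5R)-4-[(1R)-1-(benzyloxy)but-2-yn-1-yl]-2,2-dimethyl-5-vinyl-1,3-dioxolane, via lithium acetylide 7 (not isolated)
Conditions: n-BuLi (2.2 equiv), THF, −78 °C; then MeI, −78 °C → rt
Reagents that add atoms: iodomethane, CI
Why: Second stage of the Corey–Fuchs alkyne synthesis (Br/Li exchange, Fritsch–Buttenberg–Wiechell shift, deprotonation) followed by C-methylation of the acetylide gives the 1-propynyl group C7≡C6–CH3.

Step 6
Reactants: 8 (4R,5R)-4-[(1R)-1-(benzyloxy)but-2-yn-1-yl]-2,2-dimethyl-5-vinyl-1,3-dioxolane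
Product: 9 (3R,4R,5R)-5-(benzyloxy)oct-1-en-6-yne-3,4-diol
Conditions: AcOH/H2O (4:1), 50 °C
Reagents that add atoms: none
Why: Acid-catalysed acetal hydrolysis releases the C3a and C8a hydroxyls without involving a stereocentre.

Step 7
Reactants: 9 (3R,4R,5R)-5-(benzyloxy)oct-1-en-6-yne-3,4-diol
Product: 11 (Z)-3-(benzyloxy)-4-(tert-butyldimethylsilyloxy)-2-ethylidene-5-vinyltetrahydrofuran (3S,4R,5R), via hydroxy enol ether 10 (not isolated)
Conditions: KOt-Bu (0.3 equiv), THF/DMF, 0 → 40 °C; then imidazole, TBSCl, rt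
Reagents that add atoms: tert-butyldimethylsilyl chloride, CC(C)(C)[Si](C)(C)Cl
Why: Base-catalysed intramolecular hydroalkoxylation in which only the C3a alkoxide has a favoured 5-exo-dig path to the alkyne (the C8a oxygen would need a four-membered ring or an endo attack), anti addition of O and H giving the Z enol ether with the methyl cis to the ring oxygen; the remaining C8a hydroxyl is silylated in the same flask so that the acid-labile hydroxy enol ether is not isolated.

Step 8
Reactants: 11 (Z)-3-(benzyloxy)-4-(tert-butyldimethylsilyloxy)-2-ethylidene-5-vinyltetrahydrofuran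
Product: 12 (2S,6R,7S)-7-(benzyloxy)-6-(tert-butyldimethylsilyloxy)-2-methylcyclohept-4-en-1-one
Conditions: toluene, Et3N (1 vol%), silylated sealed tube, 170 °C
Reagents that add atoms: none
Why: Thermal [3,3]-sigmatropic (Claisen) shift of the allyl vinyl ether C6=C7–O–C3a–C4=C5, the known ring enlargement of 2-alkylidene-5-vinyltetrahydrofurans to cyclohept-4-enones. Because both termini hang on one five-membered ring, the shift must pass through a boat-like, oxygen-bridged bicyclic transition state; the seven-membered carbocycle closes by C5–C6 bond formation while the ring C3a–O bond breaks, a two-carbon ring expansion and not a cyclisation onto an outside π bond. C6 is the only new stereocentre: the vinyl group on C3a (cis to the C8 benzyloxy group, trans to the C8a silyloxy group) can reach only the lower face of the enol ether, and the Z geometry places the methyl on the oxygen-bridge side, which together should give 6S. The step therefore needs a geometrically pure enol ether, secured by the anti addition in step 7, and the absence of acid, which would move the exocyclic double bond into the ring; the amine buffer and silylated glass answer that. C8 and C8a take no part, and C3a gives up its configuration after relaying it to C6.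

Step 9
Reactants: 12 (2S,6R,7S)-7-(benzyloxy)-6-(tert-butyldimethylsilyloxy)-2-methylcyclohept-4-en-1-one
Product: 13 (2S,6R,7S)-7-(benzyloxy)-6-hydroxy-2-methylcyclohept-4-en-1-one
Conditions: HF·pyridine, pyridine/THF, 0 °C → rt
Reagents that add atoms: none
Why: Fluoride-mediated desilylation under buffered, non-basic conditions should free the allylic C8a hydroxyl without β-elimination or C6 epimerisation of the β-oxygenated ketone.

Step 10
Reactants: 13 (2S,6R,7S)-7-(benzyloxy)-6-hydroxy-2-methylcyclohept-4-en-1-one; 14 ethyl 1-propenyl ether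
Product: 15 (2S,6R,7S)-7-(benzyloxy)-6-(2-bromo-1-ethoxypropoxy)-2-methylcyclohept-4-en-1-one (side-chain diastereomers)
Conditions: NBS, CH2Cl2, −40 → 0 °C
Reagents that add atoms: N-bromosuccinimide, O=C1CCC(=O)N1Br
Why: Haloacetalisation (first stage of the Ueno–Stork sequence): NBS brominates the electron-rich enol ether far faster than the ring alkene and the allylic alcohol traps the oxocarbenium ion, which ties a 2-bromopropanal acetal to the C8a oxygen.

Step 11
Reactants: 15 (2S,6R,7S)-7-(benzyloxy)-6-(2-bromo-1-ethoxypropoxy)-2-methylcyclohept-4-en-1-one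
Product: 16 (3aS,6S,8S,8aR)-8-(benzyloxy)-2-ethoxy-3,6-dimethyloctahydro-7H-cyclohepta[b]furan-7-one (epimers at C2 and C3)
Conditions: Bu3SnH (slow addition), AIBN (cat.), benzene, 80 °C
Reagents that add atoms: none
Why: Ueno–Stork radical cyclisation: the secondary radical adds 5-exo-trig to C3a of the C3a=C4 bond on the face of the C8a oxygen, since a five-membered ring fused to the cycloheptene can only be cis, which forms C3–C3a and sets C3a (S); the C4 radical is reduced by the stannane, and C3 and the acetal carbon are not controlled here.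

Step 12
Reactants: 16 (3aS,6S,8S,8aR)-8-(benzyloxy)-2-ethoxy-3,6-dimethyloctahydro-7H-cyclohepta[b]furan-7-one
Product: 17 (3aS,6S,8S,8aR)-8-(benzyloxy)-3,6-dimethylhexahydro-2H-cyclohepta[b]furan-2,7(3H)-dione (epimers at C3)
Conditions: CrO3, H2SO4, H2O, acetone, 0 °C
Reagents that add atoms: water, O
Why: Jones oxidation converts the ethyl lactol ether directly into the γ-lactone (acetal hydrolysis, then oxidation of the lactol) and removes the acetal stereocentre, while the ketone and the benzyl ether are inert.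

Step 13
Reactants: 18 (S)-but-3-yn-2-ol
Product: 19 (S)-tert-butyl(but-3-yn-2-yloxy)dimethylsilane
Conditions: TBSCl, imidazole, DMF, rt
Reagents that add atoms: tert-butyldimethylsilyl chloride, CC(C)(C)[Si](C)(C)Cl
Why: Standard silylation of a secondary alcohol; the C3' stereocentre comes from the chiral pool and is not touched.

Step 14
Reactants: 17 (3aS,6S,8S,8aR)-8-(benzyloxy)-3,6-dimethylhexahydro-2H-cyclohepta[b]furan-2,7(3H)-dione; 19 (S)-tert-butyl(but-3-yn-2-yloxy)dimethylsilane
Product: 22 (3aS,6S,7R,8S,8aR)-8-(benzyloxy)-7-[(3S)-3-(tert-butyldimethylsilyloxy)but-1-yn-1-yl]-7-hydroxy-3,6-dimethyloctahydro-2H-cyclohepta[b]furan-2-one (epimers at C3), via lithium acetylide 20 (not isolated), via alkynylcerium dichloride 21 (not isolated)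
Conditions: n-BuLi, THF, −78 °C; CeCl3, −78 °C; then 17, −78 °C
Reagents that add atoms: none
Why: Organocerium addition (Imamoto) of the acetylide to the hindered, enolisable ketone, chemoselective over the lactone and free of E1cB loss of the β-acyloxy group; cerium chelation between the C7 carbonyl and the C8 benzyloxy oxygen should hold that group near the carbonyl plane and push the trans C6 methyl pseudoaxial on the lower face, so the slim nucleophile should enter from the upper, convex face (anti to the C6 methyl and the lactone) and leave the C7 hydroxyl cis to C6–CH3 and trans to C8–O.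

Step 15
Reactants: 22 (3aS,6S,7R,8S,8aR)-8-(benzyloxy)-7-[(3S)-3-(tert-butyldimethylsilyloxy)but-1-yn-1-yl]-7-hydroxy-3,6-dimethyloctahydro-2H-cyclohepta[b]furan-2-one
Product: 24 (3R,3aS,6S,7R,8S,8aR)-8-(benzyloxy)-7-[(3S)-3-(tert-butyldimethylsilyloxy)but-1-yn-1-yl]-7-hydroxy-3,6-dimethyloctahydro-2H-cyclohepta[b]furan-2-one, via dilithium alkoxide enolate 23 (not isolated)
Conditions: LDA (2.5 equiv), THF, −78 °C; then 2,6-di-tert-butyl-4-methylphenol, −78 °C
Reagents that add atoms: none
Why: Deprotonation to the alkoxide–lactone enolate and kinetic protonation by a bulky phenol from the convex face of the cis-fused lactone (the face of H3a and H8a) should place the C3 methyl on the concave face, cis to C4, as the target requires (3R).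

Step 16
Reactants: 24 (3R,3aS,6S,7R,8S,8aR)-8-(benzyloxy)-7-[(3S)-3-(tert-butyldimethylsilyloxy)but-1-yn-1-yl]-7-hydroxy-3,6-dimethyloctahydro-2H-cyclohepta[b]furan-2-one
Product: 26 (3R,3aS,6S,7S,8S,8aR)-8-(benzyloxy)-7-[(3S)-3-(tert-butyldimethylsilyloxy)butanoyl]-7-hydroxy-3,6-dimethyloctahydro-2H-cyclohepta[b]furan-2-one, via alkylidene cyclic carbonate 25 (not isolated)
Conditions: AgOAc (10 mol%), DBU (20 mol%), CO2 (1 atm), MeCN/H2O, rt → 40 °C
Reagents that add atoms: water, O; carbon dioxide, O=C=O (its oxygen is delivered to C1' through the carbonate and CO2 is returned)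
Why: CO2-assisted hydration of a tertiary propargylic alcohol: the carbonate formed on the C7 oxygen adds 5-exo-dig to the silver-activated alkyne, so oxygen can only arrive at C1', and hydrolysis of the alkylidene carbonate with loss of CO2 should give the α-hydroxy ketone with C2' as CH2.

Step 17
Reactants: 26 (3R,3aS,6S,7S,8S,8aR)-8-(benzyloxy)-7-[(3S)-3-(tert-butyldimethylsilyloxy)butanoyl]-7-hydroxy-3,6-dimethyloctahydro-2H-cyclohepta[b]furan-2-one
Product: 27 (3R,3aS,6S,7S,8S,8aR)-7-[(3S)-3-(tert-butyldimethylsilyloxy)butanoyl]-7,8-dihydroxy-3,6-dimethyloctahydro-2H-cyclohepta[b]furan-2-one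
Conditions: H2 (1 atm), 10% Pd/C, EtOAc, rt
Reagents that add atoms: none
Why: Catalytic hydrogenolysis of the benzyl ether; ketone, lactone and silyl ether are inert and no C=C bond remains in the molecule.

Step 18
Reactants: 27 (3R,3aS,6S,7S,8S,8aR)-7-[(3S)-3-(tert-butyldimethylsilyloxy)butanoyl]-7,8-dihydroxy-3,6-dimethyloctahydro-2H-cyclohepta[b]furan-2-one; 28 angelic acid
Product: 30 (3R,3aS,6S,7S,8S,8aR)-7-[(3S)-3-(tert-butyldimethylsilyloxy)butanoyl]-7-hydroxy-3,6-dimethyl-2-oxooctahydro-2H-cyclohepta[b]furan-8-yl (2Z)-2-methylbut-2-enoate, via mixed anhydride 29 (not isolated)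
Conditions: 2,4,6-trichlorobenzoyl chloride, Et3N, toluene, rt; then 27, 80 °C
Reagents that add atoms: none
Why: Yamaguchi-type esterification through the angelic 2,4,6-trichlorobenzoic mixed anhydride without a nucleophilic catalyst, conditions known to keep the Z (angelate) geometry; the secondary C8 hydroxyl should react, the tertiary C7 hydroxyl should not, and the C3' oxygen is still silylated.

Step 19
Reactants: 30 (3R,3aS,6S,7S,8S,8aR)-7-[(3S)-3-(tert-butyldimethylsilyloxy)butanoyl]-7-hydroxy-3,6-dimethyl-2-oxooctahydro-2H-cyclohepta[b]furan-8-yl (2Z)-2-methylbut-2-enoate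
Product: 31 (3R,3aS,6S,7S,8S,8aR)-7-hydroxy-7-[(3S)-3-hydroxybutanoyl]-3,6-dimethyl-2-oxooctahydro-2H-cyclohepta[b]furan-8-yl (2Z)-2-methylbut-2-enoate (target)
Conditions: HF·pyridine, THF, 0 °C → rt
Reagents that add atoms: none
Why: Acidic fluoride desilylation frees the C3' hydroxyl without base, so neither elimination or retro-aldol cleavage of the β-hydroxy ketone nor angelate-to-tiglate isomerisation is expected.

**Compound list**

1 | 2,3:5,6-di-O-isopropylidene-α-D-mannofuranose | O[C@@H]1[C@H]2OC(C)(C)O[C@H]2[C@H](O1)[C@H]1COC(C)(C)O1 | starting material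
2 | 1,2-dideoxy-3,4:6,7-di-O-isopropylidene-D-manno-hept-1-enitol | C=C[C@H]1OC(C)(C)O[C@H]1[C@H](O)[C@H]1COC(C)(C)O1 | intermediate
3 | 5-O-benzyl-1,2-dideoxy-3,4:6,7-di-O-isopropylidene-D-manno-hept-1-enitol | C=C[C@H]1OC(C)(C)O[C@H]1[C@H](OCc1ccccc1)[C@H]1COC(C)(C)O1 | intermediate
4 | 5-O-benzyl-1,2-dideoxy-3,4-O-isopropylidene-D-manno-hept-1-enitol (6,7-diol, not isolated) | C=C[C@H]1OC(C)(C)O[C@H]1[C@H](OCc1ccccc1)[C@H](O)CO | intermediate
5 | 2-O-benzyl-5,6-dideoxy-3,4-O-isopropylidene-aldehydo-D-arabino-hex-5-enose | C=C[C@H]1OC(C)(C)O[C@H]1[C@H](OCc1ccccc1)C=O | intermediate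
6 | 3-O-benzyl-1,1-dibromo-1,2,6,7-tetradeoxy-4,5-O-isopropylidene-D-arabino-hepta-1,6-dienitol | C=C[C@H]1OC(C)(C)O[C@H]1[C@H](OCc1ccccc1)C=C(Br)Br | intermediate
7 | lithium acetylide of 3-O-benzyl-1,2,6,7-tetradeoxy-4,5-O-isopropylidene-D-arabino-hept-6-en-1-ynitol (not isolated) | C=C[C@H]1OC(C)(C)O[C@H]1[C@H](OCc1ccccc1)C#C[Li] | intermediate
8 | (4R,5R)-4-[(1R)-1-(benzyloxy)but-2-yn-1-yl]-2,2-dimethyl-5-vinyl-1,3-dioxolane | C=C[C@H]1OC(C)(C)O[C@H]1[C@H](OCc1ccccc1)C#CC | intermediate
9 | (3R,4R,5R)-5-(benzyloxy)oct-1-en-6-yne-3,4-diol | C=C[C@@H](O)[C@@H](O)[C@H](OCc1ccccc1)C#CC | intermediate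
10 | (2R,3R,4S,5Z)-4-(benzyloxy)-5-ethylidene-2-vinyltetrahydrofuran-3-ol (not isolated) | C/C=C1\O[C@H](C=C)[C@@H](O)[C@@H]1OCc1ccccc1 | intermediate
11 | (Z)-3-(benzyloxy)-4-(tert-butyldimethylsilyloxy)-2-ethylidene-5-vinyltetrahydrofuran (3S,4R,5R) | C/C=C1\O[C@H](C=C)[C@@H](O[Si](C)(C)C(C)(C)C)[C@@H]1OCc1ccccc1 | intermediate
12 | (2S,6R,7S)-7-(benzyloxy)-6-(tert-butyldimethylsilyloxy)-2-methylcyclohept-4-en-1-one | c1ccccc1CO[C@H]1[C@H](O[Si](C)(C)C(C)(C)C)C=CC[C@H](C)C1=O | intermediate
13 | (2S,6R,7S)-7-(benzyloxy)-6-hydroxy-2-methylcyclohept-4-en-1-one | c1ccccc1CO[C@H]1[C@H](O)C=CC[C@H](C)C1=O | intermediate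
14 | ethyl 1-propenyl ether (E/Z mixture) | CC=COCC | starting material
15 | (2S,6R,7S)-7-(benzyloxy)-6-(2-bromo-1-ethoxypropoxy)-2-methylcyclohept-4-en-1-one (side-chain diastereomers) | c1ccccc1CO[C@H]1[C@H](OC(OCC)C(C)Br)C=CC[C@H](C)C1=O | intermediate
16 | (3aS,6S,8S,8aR)-8-(benzyloxy)-2-ethoxy-3,6-dimethyloctahydro-7H-cyclohepta[b]furan-7-one (epimers at C2 and C3) | c1ccccc1CO[C@H]1[C@@H]2OC(OCC)C(C)[C@@H]2CC[C@H](C)C1=O | intermediate
17 | (3aS,6S,8S,8aR)-8-(benzyloxy)-3,6-dimethylhexahydro-2H-cyclohepta[b]furan-2,7(3H)-dione (epimers at C3) | c1ccccc1CO[C@H]1[C@@H]2OC(=O)C(C)[C@@H]2CC[C@H](C)C1=O | intermediate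
18 | (S)-but-3-yn-2-ol | C[C@H](O)C#C | starting material
19 | (S)-tert-butyl(but-3-yn-2-yloxy)dimethylsilane | C[C@H](O[Si](C)(C)C(C)(C)C)C#C | intermediate
20 | lithium acetylide of 19 (not isolated) | C[C@H](O[Si](C)(C)C(C)(C)C)C#C[Li] | intermediate
21 | alkynylcerium dichloride from 20 (not isolated) | C[C@H](O[Si](C)(C)C(C)(C)C)C#C[Ce](Cl)Cl | intermediate
22 | (3aS,6S,7R,8S,8aR)-8-(benzyloxy)-7-[(3S)-3-(tert-butyldimethylsilyloxy)but-1-yn-1-yl]-7-hydroxy-3,6-dimethyloctahydro-2H-cyclohepta[b]furan-2-one (epimers at C3) | c1ccccc1CO[C@H]1[C@@H]2OC(=O)C(C)[C@@H]2CC[C@H](C)[C@@]1(O)C#C[C@H](C)O[Si](C)(C)C(C)(C)C | intermediate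
23 | dilithium C7-alkoxide lactone enolate of 22 (not isolated) | c1ccccc1CO[C@H]1[C@@H]2OC(O[Li])=C(C)[C@@H]2CC[C@H](C)[C@@]1(O[Li])C#C[C@H](C)O[Si](C)(C)C(C)(C)C | intermediate
24 | (3R,3aS,6S,7R,8S,8aR)-8-(benzyloxy)-7-[(3S)-3-(tert-butyldimethylsilyloxy)but-1-yn-1-yl]-7-hydroxy-3,6-dimethyloctahydro-2H-cyclohepta[b]furan-2-one | c1ccccc1CO[C@H]1[C@@H]2OC(=O)[C@H](C)[C@@H]2CC[C@H](C)[C@@]1(O)C#C[C@H](C)O[Si](C)(C)C(C)(C)C | intermediate
25 | spiro cyclic carbonate of 24 bridging O–C7 and O–C1' with a (Z)-C1'=C2' bond (4-alkylidene-1,3-dioxolan-2-one, not isolated) | c1ccccc1CO[C@H]1[C@@H]2OC(=O)[C@H](C)[C@@H]2CC[C@H](C)[C@@]1(OC(=O)O3)/C3=C/[C@H](C)O[Si](C)(C)C(C)(C)C | intermediate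
26 | (3R,3aS,6S,7S,8S,8aR)-8-(benzyloxy)-7-[(3S)-3-(tert-butyldimethylsilyloxy)butanoyl]-7-hydroxy-3,6-dimethyloctahydro-2H-cyclohepta[b]furan-2-one | c1ccccc1CO[C@H]1[C@@H]2OC(=O)[C@H](C)[C@@H]2CC[C@H](C)[C@@]1(O)C(=O)C[C@H](C)O[Si](C)(C)C(C)(C)C | intermediate
27 | (3R,3aS,6S,7S,8S,8aR)-7-[(3S)-3-(tert-butyldimethylsilyloxy)butanoyl]-7,8-dihydroxy-3,6-dimethyloctahydro-2H-cyclohepta[b]furan-2-one | O[C@H]1[C@@H]2OC(=O)[C@H](C)[C@@H]2CC[C@H](C)[C@@]1(O)C(=O)C[C@H](C)O[Si](C)(C)C(C)(C)C | intermediate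
28 | angelic acid, (Z)-2-methylbut-2-enoic acid | C/C=C(/C)C(=O)O | starting material
29 | angelic 2,4,6-trichlorobenzoic anhydride (not isolated) | C/C=C(/C)C(=O)OC(=O)c1c(Cl)cc(Cl)cc1Cl | intermediate
30 | (3R,3aS,6S,7S,8S,8aR)-7-[(3S)-3-(tert-butyldimethylsilyloxy)butanoyl]-7-hydroxy-3,6-dimethyl-2-oxooctahydro-2H-cyclohepta[b]furan-8-yl (2Z)-2-methylbut-2-enoate | C/C=C(/C)C(=O)O[C@H]1[C@@H]2OC(=O)[C@H](C)[C@@H]2CC[C@H](C)[C@@]1(O)C(=O)C[C@H](C)O[Si](C)(C)C(C)(C)C | intermediate
31 | (3R,3aS,6S,7S,8S,8aR)-7-hydroxy-7-[(3S)-3-hydroxybutanoyl]-3,6-dimethyl-2-oxooctahydro-2H-cyclohepta[b]furan-8-yl (2Z)-2-methylbut-2-enoate | C/C=C(/C)C(=O)O[C@H]1[C@@H]2OC(=O)[C@H](C)[C@@H]2CC[C@H](C)[C@@]1(O)C(=O)C[C@H](C)O | target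

**Step count.** Total: 19 steps. Longest linear sequence: 18 steps (steps 1–12 and 14–19 from 1); step 13 is a one-step side branch.

**Steps most likely to fail**

1. Step 8 (Claisen ring expansion). What may go wrong: acid-catalysed drift of the exocyclic double bond into the ring before the shift, or loss of silanol and epimerisation at C6 in the β-silyloxy ketone during long heating. Fallback: from 11, the shift is promoted at low temperature with i-Bu3Al (CH2Cl2, −78 °C → rt), a trialkylaluminium-promoted Claisen ring enlargement in which the aluminium-bound ketone is reduced in the flask by hydride transfer from an isobutyl group. This should give (2S,6R,7R)-7-(benzyloxy)-6-(tert-butyldimethylsilyloxy)-2-methylcyclohept-4-en-1-ol F1 as a mixture of carbinol epimers. Oxidation with Dess–Martin periodinane buffered by NaHCO3 returns to 12.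

2. Step 14 (C7 alkynylation). What may go wrong: poor or reversed facial selectivity, should attack anti to the C8 benzyloxy group win over the chelated pathway; enolisation of the ketone is a lesser concern. Fallback (carbon first, oxygen last), from 17:
- Commercial (S)-butane-1,3-diol is converted with I2/PPh3/imidazole into (S)-4-iodobutan-2-ol F2, silylated (TBSCl, imidazole) to (S)-tert-butyl[(4-iodobutan-2-yl)oxy]dimethylsilane F3 and heated with PPh3 in MeCN to (S)-[3-(tert-butyldimethylsilyloxy)butyl]triphenylphosphonium iodide F4.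
- The ylide of F4 (NaHMDS, THF) is condensed with 17 to the C7-alkylidene lactone F5 (E/Z mixture, epimers at C3).
- LDA and 2,6-di-tert-butyl-4-methylphenol, as in step 15, give the 3R alkylidene lactone F6.
- OsO4 (cat.)/NMO, which should add anti to the allylic C8 benzyloxy group (Kishi's rule) and so use the same facial bias to put oxygen on the lower face, gives the C7,C1'-diol F7.
- Oxidation of the secondary C1' hydroxyl of F7 with Dess–Martin periodinane comes back to the route at 26.

3. Step 7 (hydroalkoxylation/silylation). What may go wrong: endo attack (5-endo by the neighbouring C8a alkoxide or 6-endo by the C3a alkoxide) or base-induced isomerisation of the propargylic ether to an allenyl ether before the sluggish addition to the methyl-capped alkyne. Fallback (olefination of a lactone in place of alkyne cyclisation), from aldehyde 5: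
- Aqueous trifluoroacetic acid removes the acetonide and the γ-hydroxy aldehyde closes to 2-O-benzyl-5,6-dideoxy-D-arabino-hex-5-enofuranose F8.
- Ag2CO3 on Celite (Fetizon oxidation, benzene, reflux) oxidises the lactol selectively to 2-O-benzyl-5,6-dideoxy-D-arabino-hex-5-enono-1,4-lactone F9.
- TBSCl/imidazole gives 2-O-benzyl-3-O-(tert-butyldimethylsilyl)-5,6-dideoxy-D-arabino-hex-5-enono-1,4-lactone F10.
- Takai–Utimoto ethylidenation (CH3CHBr2, TiCl4, Zn, TMEDA, THF), expected to be Z-selective because the methyl avoids the substituted C8 side, comes back to the route at 11.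

**Further compounds**

F1 | step 8 | (2S,6R,7R)-7-(benzyloxy)-6-(tert-butyldimethylsilyloxy)-2-methylcyclohept-4-en-1-ol (carbinol epimers) | c1ccccc1CO[C@H]1[C@H](O[Si](C)(C)C(C)(C)C)C=CC[C@H](C)C1O
F2 | step 14 | (S)-4-iodobutan-2-ol | C[C@H](O)CCI
F3 | step 14 | (S)-tert-butyl[(4-iodobutan-2-yl)oxy]dimethylsilane | C[C@H](O[Si](C)(C)C(C)(C)C)CCI
F4 | step 14 | (S)-[3-(tert-butyldimethylsilyloxy)butyl]triphenylphosphonium iodide | C[C@H](O[Si](C)(C)C(C)(C)C)CC[P+](c1ccccc1)(c1ccccc1)c1ccccc1.[I-]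
F5 | step 14 | (3aS,6S,8R,8aR)-8-(benzyloxy)-7-[(3S)-3-(tert-butyldimethylsilyloxy)butylidene]-3,6-dimethyloctahydro-2H-cyclohepta[b]furan-2-one (E/Z, epimers at C3) | c1ccccc1CO[C@H]1[C@@H]2OC(=O)C(C)[C@@H]2CC[C@H](C)C1=CC[C@H](C)O[Si](C)(C)C(C)(C)C
F6 | step 14 | (3R,3aS,6S,8R,8aR)-8-(benzyloxy)-7-[(3S)-3-(tert-butyldimethylsilyloxy)butylidene]-3,6-dimethyloctahydro-2H-cyclohepta[b]furan-2-one (E/Z) | c1ccccc1CO[C@H]1[C@@H]2OC(=O)[C@H](C)[C@@H]2CC[C@H](C)C1=CC[C@H](C)O[Si](C)(C)C(C)(C)C
F7 | step 14 | (3R,3aS,6S,7R,8S,8aR)-8-(benzyloxy)-7-[(3S)-3-(tert-butyldimethylsilyloxy)-1-hydroxybutyl]-7-hydroxy-3,6-dimethyloctahydro-2H-cyclohepta[b]furan-2-one (C1' epimers) | c1ccccc1CO[C@H]1[C@@H]2OC(=O)[C@H](C)[C@@H]2CC[C@H](C)[C@@]1(O)C(O)C[C@H](C)O[Si](C)(C)C(C)(C)C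
F8 | step 7 | 2-O-benzyl-5,6-dideoxy-D-arabino-hex-5-enofuranose (anomers) | OC1O[C@H](C=C)[C@@H](O)[C@@H]1OCc1ccccc1
F9 | step 7 | 2-O-benzyl-5,6-dideoxy-D-arabino-hex-5-enono-1,4-lactone | O=C1O[C@H](C=C)[C@@H](O)[C@@H]1OCc1ccccc1
F10 | step 7 | 2-O-benzyl-3-O-(tert-butyldimethylsilyl)-5,6-dideoxy-D-arabino-hex-5-enono-1,4-lactone | O=C1O[C@H](C=C)[C@@H](O[Si](C)(C)C(C)(C)C)[C@@H]1OCc1ccccc1
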